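**Retrosynthetic overview**

1. The target 23 comes from its ethyl ether 21 by BBr3 dealkylation. Ring A of 21 is cut across C1–C2 and C5–C6 into dibromopyrone 18 and ethoxyacetylene 19 ([4+2] cycloaddition, then loss of CO2). The strategy rests on the substitution pattern of ring A: OH at C1, aryloxy at C2, Br at C3, H at C4, Br at C5, H at C6. C2–C5 map onto C3–C6 of a 3-aryloxy-4,6-dibromo-2-pyrone, and C1 and C6 are the two alkyne carbons.
2. Pyrone 18 comes from hydroxychloropyrone 15 with POBr3. Compound 15 comes from O–H insertion of phenol 9 into the rhodium carbenoid of diazopyrandione 14 (made from malonyl dichloride 10). This makes the most hindered ether bond, between ring A C2 and the ring B oxygen, without an arylation.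
3. Phenol 9 (rings B and C) comes from SNAr of tribromoguaiacol 2 on 4-bromo-1-fluoro-2-nitrobenzene 3, conversion of nitro to iodo, and O-demethylation. Compound 2 comes from 5-bromo-2-methoxyphenol 1.
4. Order of ring formation: rings B and C are bought as arenes, the pyrone ring is made in step 6, and ring A is closed in step 10.

Key step: step 10

Remark on the chemistry: 5-bromo-2-methoxyphenol is used as the ring B starting material because its bromine para to methoxy fixes the tribromo pattern, which direct tribromination of guaiacol might not.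

**Route**

Step 1
Reactants: 1 5-bromo-2-methoxyphenol
Product: 2 2,3,4-tribromo-6-methoxyphenol
Conditions: Br2 (2.1 equiv), AcOH, 20 °C
Reagents that add atoms: bromine, BrBr
Why: Electrophilic aromatic bromination, in which the free hydroxyl directs the two new bromines to its para and ortho positions and leaves the position ortho to methoxy and meta to hydroxyl free.

Step 2
Reactants: 2 2,3,4-tribromo-6-methoxyphenol; 3 4-bromo-1-fluoro-2-nitrobenzene
Product: 4 4-bromo-2-nitro-1-(2,3,4-tribromo-6-methoxyphenoxy)benzene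
Conditions: K2CO3, DMF, 90 °C
Reagents that add atoms: none
Why: Nucleophilic aromatic substitution (SNAr) of the fluoride activated by the ortho nitro group; the ring bromine is meta to nitro and is not displaced, and di-ortho-substituted bromophenoxides are competent nucleophiles here.

Step 3
Reactants: 4 4-bromo-2-nitro-1-(2,3,4-tribromo-6-methoxyphenoxy)benzene
Product: 5 5-bromo-2-(2,3,4-tribromo-6-methoxyphenoxy)aniline
Conditions: Fe powder, AcOH, EtOH, 70 °C
Reagents that add atoms: none
Why: Béchamp-type dissolving-metal reduction of the nitro group, which leaves aryl bromides and the diaryl ether untouched.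

Step 4
Reactants: 5 5-bromo-2-(2,3,4-tribromo-6-methoxyphenoxy)aniline
Product: 7 4-bromo-2-iodo-1-(2,3,4-tribromo-6-methoxyphenoxy)benzene, via diazonium hydrogensulfate 6 (not isolated)
Conditions: NaNO2, H2SO4, AcOH/H2O, 0 °C; then KI, H2O, 0 to 20 °C
Reagents that add atoms: potassium iodide, [K+].[I-] (sodium nitrite, [Na+].[O-]N=O, supplies the second nitrogen of 6 only)
Why: Diazotisation followed by Sandmeyer-type iodo-dediazoniation, which needs no copper; both positions of ring B ortho to the ether oxygen are substituted, so Pschorr-type ring closure has no site.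

Step 5
Reactants: 7 4-bromo-2-iodo-1-(2,3,4-tribromo-6-methoxyphenoxy)benzene
Product: 9 3,4,5-tribromo-2-(4-bromo-2-iodophenoxy)phenol, via aryloxydibromoborane 8 (not isolated)
Conditions: BBr3 (3 equiv), CH2Cl2, −78 to 20 °C; then H2O
Reagents that add atoms: none
Why: Lewis-acid cleavage of an aryl methyl ether with BBr3, which leaves the diaryl ether and the aryl halides intact; hydrolysis of 8 releases the phenol.

Step 6
Reactants: 10 malonyl dichloride (two molecules)
Product: 13 6-chloro-4-hydroxy-2H-pyran-2-one, via pyrone acid chloride 11 (not isolated), via pyrone carboxylic acid 12 (not isolated)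
Conditions: neat, 20 °C, 10 d (N2, HCl vented); then H2O, 1,4-dioxane, 50 °C
Reagents that add atoms: none
Why: Self-condensation of malonyl dichloride (C-acylation of one molecule by another and lactonisation with loss of HCl) should give acid chloride 11, whose hydrolysis gives the β-keto-acid-type 12 that decarboxylates on warming.

Step 7
Reactants: 13 6-chloro-4-hydroxy-2H-pyran-2-one
Product: 14 6-chloro-3-diazo-2H-pyran-2,4(3H)-dione
Conditions: 4-acetamidobenzenesulfonyl azide (1.1 equiv), iPr2NEt (1.1 equiv), MeCN, 0 °C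
Reagents that add atoms: 4-acetamidobenzenesulfonyl azide, CC(=O)Nc1ccc(cc1)S(=O)(=O)N=[N+]=[N-]
Why: Regitz diazo transfer to the acidic C3 position of a cyclic 1,3-dicarbonyl compound; the hindered amine and low temperature are chosen to spare the C6 chloride.

Step 8
Reactants: 9 3,4,5-tribromo-2-(4-bromo-2-iodophenoxy)phenol; 14 6-chloro-3-diazo-2H-pyran-2,4(3H)-dione
Product: 15 6-chloro-4-hydroxy-3-[3,4,5-tribromo-2-(4-bromo-2-iodophenoxy)phenoxy]-2H-pyran-2-one
Conditions: Rh2(OAc)4 (2 mol %), ClCH2CH2Cl, 70 °C, 14 (1.5 equiv) added over 4 h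
Reagents that add atoms: none
Why: Rh2(OAc)4-catalysed carbenoid O–H insertion, in which the phenol oxygen attacks the electrophilic carbenoid carbon and proton transfer with enolisation gives the 4-hydroxy-2-pyrone; the hindered C–O bond is thus formed at a carbenoid and not by substitution at a crowded aryl carbon.

Step 9
Reactants: 15 6-chloro-4-hydroxy-3-[3,4,5-tribromo-2-(4-bromo-2-iodophenoxy)phenoxy]-2H-pyran-2-one
Product: 18 4,6-dibromo-3-[3,4,5-tribromo-2-(4-bromo-2-iodophenoxy)phenoxy]-2H-pyran-2-one, via phosphorodibromidate 16 (not isolated), via bromochloropyrone 17 (not isolated)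
Conditions: POBr3 (6 equiv), PhMe, 110 °C, slow N2 sweep
Reagents that add atoms: phosphorus oxybromide, O=P(Br)(Br)Br
Why: Deoxybromination of a 4-hydroxy-2-pyrone with POBr3 (bromide addition–elimination on 16) is joined by halide exchange at the acyl-chloride-like C6 of 17 by the same addition–elimination, driven to the bromide by the large bromide excess and by removal of HCl in the gas stream.

Step 10
Reactants: 18 4,6-dibromo-3-[3,4,5-tribromo-2-(4-bromo-2-iodophenoxy)phenoxy]-2H-pyran-2-one; 19 ethoxyacetylene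
Product: 21 1,2,3-tribromo-4-(4-bromo-2-iodophenoxy)-5-(2,4-dibromo-6-ethoxyphenoxy)benzene, via bicyclic lactone 20 (not isolated)
Conditions: 19 (8 equiv, hexane solution), solid K2CO3, PhMe, sealed tube, 85 °C
Reagents that add atoms: none
Why: Proposed new method: the nucleophilic terminal carbon of ynol ether 19 should bond to C6 of the electron-poor pyrone 18 and the ethoxy-bearing carbon to C3 in an asynchronous, inverse-electron-demand [4+2] cycloaddition, and the bridged lactone 20 should then lose CO2 by retro-[4+2] because the product is a benzene ring; the closest known reaction type is the Diels–Alder/decarboxylation sequence of bromo-2-pyrones with alkoxyalkynes and other electron-rich alkynes, which has not been run on a 3-aryloxy-4,6-dibromo-2-pyrone. Ring A is closed by intermolecular [4+2] cycloaddition, which forms its C1–C2 and C5–C6 bonds in a six-membered carbocycle, followed by cycloreversion. The two bridgehead stereocentres of 20 form as a racemate and are erased on aromatisation, so no stereocentre has to be controlled. The step needs the regiochemistry that joins the ethoxy carbon to pyrone C3, and the substrate secures it by matched polarisation: C6 carries bromine and the ring oxygen and is the most electrophilic diene terminus, while C3 carries the aryloxy donor and accepts the oxocarbenium-like alkyne carbon. Substitution of the C6 bromine without ring closure is the competing path; it is held back by the non-polar medium, which disfavours a separated zwitterion, by solid K2CO3, which removes traces of HBr that would destroy the ynol ether, and by a temperature below that at which ethoxyacetylene loses ethylene.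

Step 11
Reactants: 21 1,2,3-tribromo-4-(4-bromo-2-iodophenoxy)-5-(2,4-dibromo-6-ethoxyphenoxy)benzene
Product: 23 3,5-dibromo-2-[3,4,5-tribromo-2-(4-bromo-2-iodophenoxy)phenoxy]phenol (bromoiesol B), via aryloxydibromoborane 22 (not isolated)
Conditions: BBr3 (3 equiv), CH2Cl2, −78 to 20 °C; then H2O
Reagents that add atoms: none
Why: BBr3 cleavage of the aryl ethyl ether at the ethyl carbon; the two diaryl ether links and all aryl halides are inert, and hydrolysis of 22 gives the ring A phenol.

**Compound list**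

1 | 5-bromo-2-methoxyphenol | COc1ccc(Br)cc1O | starting material
2 | 2,3,4-tribromo-6-methoxyphenol | COc1cc(Br)c(Br)c(Br)c1O | intermediate
3 | 4-bromo-1-fluoro-2-nitrobenzene | O=[N+]([O-])c1cc(Br)ccc1F | starting material
4 | 4-bromo-2-nitro-1-(2,3,4-tribromo-6-methoxyphenoxy)benzene | COc1cc(Br)c(Br)c(Br)c1Oc1ccc(Br)cc1[N+](=O)[O-] | intermediate
5 | 5-bromo-2-(2,3,4-tribromo-6-methoxyphenoxy)aniline | COc1cc(Br)c(Br)c(Br)c1Oc1ccc(Br)cc1N | intermediate
6 | 5-bromo-2-(2,3,4-tribromo-6-methoxyphenoxy)benzenediazonium hydrogensulfate | COc1cc(Br)c(Br)c(Br)c1Oc1ccc(Br)cc1[N+]#N.OS(=O)(=O)[O-] | intermediate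
7 | 4-bromo-2-iodo-1-(2,3,4-tribromo-6-methoxyphenoxy)benzene | COc1cc(Br)c(Br)c(Br)c1Oc1ccc(Br)cc1I | intermediate
8 | dibromo[3,4,5-tribromo-2-(4-bromo-2-iodophenoxy)phenoxy]borane | BrB(Br)Oc1cc(Br)c(Br)c(Br)c1Oc1ccc(Br)cc1I | intermediate
9 | 3,4,5-tribromo-2-(4-bromo-2-iodophenoxy)phenol | Oc1cc(Br)c(Br)c(Br)c1Oc1ccc(Br)cc1I | intermediate
10 | malonyl dichloride | O=C(Cl)CC(Cl)=O | starting material
11 | 6-chloro-4-hydroxy-2-oxo-2H-pyran-3-carbonyl chloride | O=C(Cl)c1c(O)cc(Cl)oc1=O | intermediate
12 | 6-chloro-4-hydroxy-2-oxo-2H-pyran-3-carboxylic acid | OC(=O)c1c(O)cc(Cl)oc1=O | intermediate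
13 | 6-chloro-4-hydroxy-2H-pyran-2-one | O=c1cc(O)cc(Cl)o1 | intermediate
14 | 6-chloro-3-diazo-2H-pyran-2,4(3H)-dione | [N-]=[N+]=C1C(=O)C=C(Cl)OC1=O | intermediate
15 | 6-chloro-4-hydroxy-3-[3,4,5-tribromo-2-(4-bromo-2-iodophenoxy)phenoxy]-2H-pyran-2-one | O=c1oc(Cl)cc(O)c1Oc1cc(Br)c(Br)c(Br)c1Oc1ccc(Br)cc1I | intermediate
16 | 6-chloro-2-oxo-3-[3,4,5-tribromo-2-(4-bromo-2-iodophenoxy)phenoxy]-2H-pyran-4-yl phosphorodibromidate | O=c1oc(Cl)cc(OP(=O)(Br)Br)c1Oc1cc(Br)c(Br)c(Br)c1Oc1ccc(Br)cc1I | intermediate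
17 | 4-bromo-6-chloro-3-[3,4,5-tribromo-2-(4-bromo-2-iodophenoxy)phenoxy]-2H-pyran-2-one | O=c1oc(Cl)cc(Br)c1Oc1cc(Br)c(Br)c(Br)c1Oc1ccc(Br)cc1I | intermediate
18 | 4,6-dibromo-3-[3,4,5-tribromo-2-(4-bromo-2-iodophenoxy)phenoxy]-2H-pyran-2-one | O=c1oc(Br)cc(Br)c1Oc1cc(Br)c(Br)c(Br)c1Oc1ccc(Br)cc1I | intermediate
19 | ethoxyacetylene | C#COCC | starting material
20 | 1,8-dibromo-5-ethoxy-4-[3,4,5-tribromo-2-(4-bromo-2-iodophenoxy)phenoxy]-2-oxabicyclo[2.2.2]octa-5,7-dien-3-one (racemic, bridgehead configurations coupled by the bicyclic frame) | CCOC1=CC2(Br)OC(=O)C1(Oc1cc(Br)c(Br)c(Br)c1Oc1ccc(Br)cc1I)C(Br)=C2 | intermediate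
21 | 1,2,3-tribromo-4-(4-bromo-2-iodophenoxy)-5-(2,4-dibromo-6-ethoxyphenoxy)benzene | CCOc1cc(Br)cc(Br)c1Oc1cc(Br)c(Br)c(Br)c1Oc1ccc(Br)cc1I | intermediate
22 | dibromo{3,5-dibromo-2-[3,4,5-tribromo-2-(4-bromo-2-iodophenoxy)phenoxy]phenoxy}borane | BrB(Br)Oc1cc(Br)cc(Br)c1Oc1cc(Br)c(Br)c(Br)c1Oc1ccc(Br)cc1I | intermediate
23 | 3,5-dibromo-2-[3,4,5-tribromo-2-(4-bromo-2-iodophenoxy)phenoxy]phenol (bromoiesol B) | Oc1cc(Br)cc(Br)c1Oc1cc(Br)c(Br)c(Br)c1Oc1ccc(Br)cc1I | target

**Step count and risk**

Total steps: 11. Longest linear sequence: 9 steps (steps 1–5, then 8–11); the pyrone branch (steps 6 and 7) joins at step 8.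

Steps most likely to fail:

1. Step 10 (proposed new method). The ynol ether may be consumed by thermal fragmentation to ketene or by acid-induced polymerisation before it cycloadds. The alkyne may also substitute the C6 bromide by addition–elimination without closing the ring, or add with the opposite orientation. Fallback, from 9 back to 23, by known chemistry that does not use the pyrone: the phenoxide of 9 (K2CO3, DMF, 100 °C) displaces the fluoride of commercial 3,5-dibromo-2-fluorobenzaldehyde (O=Cc1cc(Br)cc(Br)c1F) by SNAr under ortho-formyl activation. This gives 3,5-dibromo-2-[3,4,5-tribromo-2-(4-bromo-2-iodophenoxy)phenoxy]benzaldehyde F1. Baeyer–Villiger (Dakin-type) oxidation with mCPBA in CH2Cl2 converts the aldehyde into 3,5-dibromo-2-[3,4,5-tribromo-2-(4-bromo-2-iodophenoxy)phenoxy]phenyl formate F2. Methanolysis (K2CO3, MeOH) then gives 23.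

2. Step 8. The carbenoid may be lost to dimerisation or to addition to an arene ring, or the phenol may add to the C6 chloride of 14 by addition–elimination instead of inserting. Fallback, from 9 back to 21, by diaryliodonium arylation:
   - 2-Ethoxyaniline (CCOc1ccccc1N) is brominated ortho and para to nitrogen (Br2, AcOH, 0 °C) to 2,4-dibromo-6-ethoxyaniline F3.
   - Diazotisation (NaNO2, H2SO4, 0 °C) gives 2,4-dibromo-6-ethoxybenzenediazonium hydrogensulfate F4, and KI gives 1,5-dibromo-3-ethoxy-2-iodobenzene F5.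
   - Oxidation with mCPBA and TsOH·H2O in MeCN gives (2,4-dibromo-6-ethoxyphenyl)(hydroxy)(tosyloxy)-λ3-iodane F6. This is trapped in the same flask with 1,3,5-trimethoxybenzene as (2,4-dibromo-6-ethoxyphenyl)(2,4,6-trimethoxyphenyl)iodonium tosylate F7.
   - The potassium phenoxide of 9 (t-BuOK, THF/PhMe, 50 °C) is arylated without metal by ligand coupling at trivalent iodine. The electron-poorer dibromoethoxyphenyl group is transferred and 21 is formed.

3. Step 9. Exchange of the C6 chloride may stop short of completion, so that chlorine is carried into ring A, or the pyrone may open at C6. Fallback, from 9 back to 23, by a nitro-activated SNAr: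
   - Commercial 2,4-dibromo-6-nitroaniline (Nc1c(Br)cc(Br)cc1[N+](=O)[O-]) is diazotised (NaNO2, H2SO4) to 2,4-dibromo-6-nitrobenzenediazonium hydrogensulfate F8. Sandmeyer reaction (CuCl, HCl) converts it into 1,5-dibromo-2-chloro-3-nitrobenzene F9.
   - The phenoxide of 9 (Cs2CO3, DMSO, 110 °C) displaces the chloride ortho to nitro to give 1,2,3-tribromo-4-(4-bromo-2-iodophenoxy)-5-(2,4-dibromo-6-nitrophenoxy)benzene F10.
   - Fe/AcOH reduction gives 3,5-dibromo-2-[3,4,5-tribromo-2-(4-bromo-2-iodophenoxy)phenoxy]aniline F11.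
   - Diazotisation (NaNO2, H2SO4, AcOH) gives 3,5-dibromo-2-[3,4,5-tribromo-2-(4-bromo-2-iodophenoxy)phenoxy]benzenediazonium hydrogensulfate F12. Copper-mediated hydroxy-dediazoniation (Cu2O, excess Cu(NO3)2, H2O, 20 °C) traps the aryl radical faster than it can cyclise and gives 23.

**Further compounds**

F1 | step 10 | 3,5-dibromo-2-[3,4,5-tribromo-2-(4-bromo-2-iodophenoxy)phenoxy]benzaldehyde | O=Cc1cc(Br)cc(Br)c1Oc1cc(Br)c(Br)c(Br)c1Oc1ccc(Br)cc1I
F2 | step 10 | 3,5-dibromo-2-[3,4,5-tribromo-2-(4-bromo-2-iodophenoxy)phenoxy]phenyl formate | O=COc1cc(Br)cc(Br)c1Oc1cc(Br)c(Br)c(Br)c1Oc1ccc(Br)cc1I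
F3 | step 8 | 2,4-dibromo-6-ethoxyaniline | CCOc1cc(Br)cc(Br)c1N
F4 | step 8 | 2,4-dibromo-6-ethoxybenzenediazonium hydrogensulfate | CCOc1cc(Br)cc(Br)c1[N+]#N.OS(=O)(=O)[O-]
F5 | step 8 | 1,5-dibromo-3-ethoxy-2-iodobenzene | CCOc1cc(Br)cc(Br)c1I
F6 | step 8 | (2,4-dibromo-6-ethoxyphenyl)(hydroxy)(tosyloxy)-λ3-iodane | CCOc1cc(Br)cc(Br)c1I(O)OS(=O)(=O)c1ccc(C)cc1
F7 | step 8 | (2,4-dibromo-6-ethoxyphenyl)(2,4,6-trimethoxyphenyl)iodonium tosylate | CCOc1cc(Br)cc(Br)c1[I+]c1c(OC)cc(OC)cc1OC.Cc1ccc(cc1)S(=O)(=O)[O-]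
F8 | step 9 | 2,4-dibromo-6-nitrobenzenediazonium hydrogensulfate | [O-][N+](=O)c1cc(Br)cc(Br)c1[N+]#N.OS(=O)(=O)[O-]
F9 | step 9 | 1,5-dibromo-2-chloro-3-nitrobenzene | [O-][N+](=O)c1cc(Br)cc(Br)c1Cl
F10 | step 9 | 1,2,3-tribromo-4-(4-bromo-2-iodophenoxy)-5-(2,4-dibromo-6-nitrophenoxy)benzene | [O-][N+](=O)c1cc(Br)cc(Br)c1Oc1cc(Br)c(Br)c(Br)c1Oc1ccc(Br)cc1I
F11 | step 9 | 3,5-dibromo-2-[3,4,5-tribromo-2-(4-bromo-2-iodophenoxy)phenoxy]aniline | Nc1cc(Br)cc(Br)c1Oc1cc(Br)c(Br)c(Br)c1Oc1ccc(Br)cc1I
F12 | step 9 | 3,5-dibromo-2-[3,4,5-tribromo-2-(4-bromo-2-iodophenoxy)phenoxy]benzenediazonium hydrogensulfate | N#[N+]c1cc(Br)cc(Br)c1Oc1cc(Br)c(Br)c(Br)c1Oc1ccc(Br)cc1I.OS(=O)(=O)[O-]
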